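Readings and results stem from a simulated flask on assumed constants, and the scatter is random.

1. West ended at 64.4% target with 0.1% of starting material left at 3.00 h, so the remainder had gone to something I could not read.

| flask | starting material | reagent | second substrate | catalyst | remark | time |
|---|---|---|---|---|---|---|
| west | 0.12 M | 3 equiv | 5 equiv | 0.5 mol% | run made earlier |  |
| north-east | 0.12 M | 3 equiv | 5 equiv | 0.25 mol% | run made earlier |  |
| north-west | 0.12 M | 3 equiv | 5 equiv | 1 mol% | run made earlier |  |
| grey | 0.12 M | 3.00 equiv | 5.00 equiv | 0.5 mol% | everything together at the start | 5.0 h |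
| violet | 0.12 M (fed, over 4.0 h) | 3.00 equiv | 5.00 equiv | 0.5 mol% | all else is in the flask from the start; the feed brings no volume worth counting | 5.0 h |
| red | 0.12 M | 3.00 equiv (fed, over 4.0 h) | 5.00 equiv | 0.5 mol% | all else is in the flask from the start; the feed brings no volume worth counting | 5.0 h |

| run | time / h | target / % | starting material / % |
|---|---|---|---|
| west | 0.250 | 42.0 | 22.9 |
| west | 0.833 | 58.8 | 5.1 |
| west | 1.33 | 61.4 | 2.9 |
| west | 2.00 | 64.5 | 1.4 |
| west | 3.00 | 64.4 | 0.1 |
| north-east | 0.500 | 35.2 | 16.8 |
| north-east | 0.833 | 41.7 | 8.6 |
| north-east | 1.50 | 46.8 | 4.8 |
| north-east | 3.00 | 49.1 | 0.1 |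
| north-east | 6.00 | 49.6 | 0.4 |
| north-west | 0.500 | 70.8 | 6.7 |
| north-west | 0.833 | 73.7 | 3.3 |
| north-west | 1.50 | 75.9 | 1.8 |
| north-west | 3.00 | 77.6 | 0.4 |
| north-west | 6.00 | 76.8 | 0 |

(scatter of a reading: 0.5 percentage points)

- a reading or a percentage of target counts all its forms, free or not
- a reading of starting material is of its free form alone

- the flask with the highest amount of target, in percent of the starting material charged ("all alike" if they lie within 1.5 percentage points) (grey / violet / red / all alike)
- final target, as a percentage of the starting material charged, in grey
- final target, as a percentage of the starting material charged, in violet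
- final target, as a percentage of the starting material charged, in red

2. I kept one number, 0.551 in west: the loss ratio ρ, starting material gone elsewhere per target formed, the inverse of a selectivity factor.

3. The last readings gave ρ = 1.01 in north-east and 0.302 in north-west. Going from north-west to west to north-east, each halving of catalyst raised ρ by a factor of 1.82, then 1.83. Across these runs ρ therefore went as catalyst to the power −0.869.

4. The ladder in west, fastest first: target plus starting material read 64.9% at 0.250 h and 64.5% at 3.00 h, a drop of 0.4 percentage points against a scatter of 0.5 points per reading, so these sums did not tell me when the loss ended. The early half-life of c(starting material) read 0.118 h, the tail's 0.626 h, longer. The feed time of 4.0 h is longer than both.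

5. Grey repeats west's recipe, so I reckoned 1/(1+ρ) = 64.5%. For violet I expected a ρ below west's if reagent lasted, but gave no number. All three runs held reagent at 3 equiv, so I gave red none either. The forecast named violet, with 64.5% in grey, 87% in violet and 50% in red: “Feeding starting material slowly keeps it dilute”.

6. The flasks gave 64.7% in grey, 54.4% in violet and 21.0% in red, so grey stood highest. Violet ended below grey, where the forecast and I had it above.

    starting material + reagent + catalyst → catalyst + target (k = 320 L² mol⁻² min⁻¹)
    second substrate + reagent + catalyst → catalyst + second product (k = 30.0 L² mol⁻² min⁻¹)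
    starting material + target ⇌ idle adduct, settled at all times (K = 4.00 L mol⁻¹)
    starting material + reagent → uncatalysed product (k = 0.0130 L mol⁻¹ min⁻¹)
    2 starting material → self-condensation product (k = 0.280 L mol⁻¹ min⁻¹)

7. At 5.0 h, ρ was 0.542 in grey, 0.667 in violet and 3.75 in red. The catalyst rule from west gave 53.8% for a neighbour of grey at 0.3 mol%, and that flask ended at 53.7%. At 50.0 h, ten times the time, grey held 64.8% and red 21.1% of target, so target had come to rest in both, though red's reagent still went from 27% to 0%. Violet had not: at 5.0 h it kept 9.32% of its starting material and 5.1% of its reagent. By 50.0 h violet's reagent stood at 0%, its target at 57.0% and its ρ at 0.743.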